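**Retrosynthetic overview**

1. Target ⇐ (methylenation, deprotection) tetracyclic C16 ketone ⇐ (key step) a vinyl ketone that already holds ring A, the 19,10-lactone and ring B with an exocyclic C8=C15 alkene; one Lewis-acid cascade makes ring D and ring C (C8, C9, C11, C12, C13, C14), ring C last.
2. Enabling feature: C16 lies between C15 and the bridgehead C13, and quaternary C8 carries the one-carbon arms C14 and C15. A carbonyl at C16 can therefore first be the Prins electrophile for the C8=C15 alkene (temporary six-membered ring C8–C15–C16–C12–C11–C9) and then the pinacol terminus, once C14 of its vinyl group bonds to C8 and C12 shifts from C16 to C13.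
3. Vinyl ketone ⇐ ring B β-keto ester (Dieckmann, C6–C8) ⇐ ring A enone lactone ⇐ aldol addition/lactonization of a glutarate-derived ester amide onto a ring A ene-1,4-dione (C9–C10 bond, lactone).
4. Ene-dione ⇐ quinone monoketal of methyl 5-methoxysalicylate by enantioselective Mukaiyama–Michael addition (C5) and C4 methylation; the 1β,2β,3β-triol is set by exo-dihydroxylation and acetonide-controlled reduction before ring B is closed.
5. Order of ring formation: ring A (arene carbons), lactone, ring B, then ring D and ring C together in the key step.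

Key step: step 14

Remark: the facial sense of the copper bis(oxazoline) catalyst in step 2 is assigned by analogy and the antipodal ligand would be used if it proved opposite; names use gibberellin numbering with the lactone bridge on the α face and C18 and the three hydroxyls on the β face, and the SMILES give the absolute configuration.

**Route**

Step 1
Reactants: 1 methyl 2-hydroxy-5-methoxybenzoate
Product: 2 methyl 3,3-dimethoxy-6-oxocyclohexa-1,4-diene-1-carboxylate
Conditions: PhI(OAc)2, MeOH, 0 °C
Reagents that add atoms: methanol, CO
Why: Oxidative dearomatization of the para-methoxyphenol with hypervalent iodine and capture by methanol at the carbon para to the hydroxyl gives the quinone monoketal, with no stereocenter formed.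

Step 2
Reactants: 2 methyl 3,3-dimethoxy-6-oxocyclohexa-1,4-diene-1-carboxylate; 3 1-(tert-butyldimethylsilyloxy)-1-methoxyethene
Product: 5 methyl (1R,6R)-5,5-dimethoxy-6-(2-methoxy-2-oxoethyl)-2-oxocyclohex-3-ene-1-carboxylate, via silyl enol ether 4 (not isolated)
Conditions: [Cu((S,S)-t-Bu-box)](SbF6)2 (10 mol%), CH2Cl2, −78 °C; then aq. citric acid, 0 °C
Reagents that add atoms: none
Why: Enantioselective Mukaiyama–Michael addition in which the β-keto ester of 2 chelates the chiral divalent copper Lewis acid, so the ketene acetal attacks only the doubly activated ring carbon (C5) on one face and sets C5 as R, while C4 stays epimerizable.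

Step 3
Reactants: 5 methyl (1R,6R)-5,5-dimethoxy-6-(2-methoxy-2-oxoethyl)-2-oxocyclohex-3-ene-1-carboxylate
Product: 6 methyl (1S,6R)-5,5-dimethoxy-6-(2-methoxy-2-oxoethyl)-1-methyl-2-oxocyclohex-3-ene-1-carboxylate
Conditions: MeI, K2CO3, acetone, rt
Reagents that add atoms: iodomethane, CI
Why: C-methylation of the β-keto ester enolate, with iodomethane approaching anti to the neighbouring pseudo-axial C5 side chain, creates the C4 quaternary center with methyl trans to that chain and the C19 ester cis to it.

Step 4
Reactants: 6 methyl (1S,6R)-5,5-dimethoxy-6-(2-methoxy-2-oxoethyl)-1-methyl-2-oxocyclohex-3-ene-1-carboxylate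
Product: 7 methyl (1S,6R)-6-(2-methoxy-2-oxoethyl)-1-methyl-2,5-dioxocyclohex-3-ene-1-carboxylate
Conditions: 1 M HCl, THF, 0 °C to rt
Reagents that add atoms: water, O
Why: Acid hydrolysis of the dimethyl ketal frees the C10 ketone as an ene-1,4-dione; the quaternary C4 blocks aromatization and the mild acid leaves C5 untouched.

Step 5
Reactants: 8 methyl 5-chloro-5-oxopentanoate
Product: 9 methyl 5-[methoxy(methyl)amino]-5-oxopentanoate
Conditions: MeNHOMe·HCl, pyridine, CH2Cl2, 0 °C
Reagents that add atoms: N,O-dimethylhydroxylamine hydrochloride, Cl.CNOC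
Why: Nucleophilic acyl substitution of the acid chloride gives the N-methoxy-N-methylamide that later becomes the vinyl ketone.

Step 6
Reactants: 7 methyl (1S,6R)-6-(2-methoxy-2-oxoethyl)-1-methyl-2,5-dioxocyclohex-3-ene-1-carboxylate; 9 methyl 5-[methoxy(methyl)amino]-5-oxopentanoate
Product: 11 enone lactone (ring A Δ1-3-ketone with 19,10-lactone; C9 bears CO2Me and the amide chain), via hydroxy triester 10 (not isolated)
Conditions: LiN(i-Pr)2, THF, −78 °C, 9 then 7; AcOH, −78 °C; then CSA (cat.), benzene, 40 °C
Reagents that add atoms: none
Why: Aldol addition of the lithium (E)-ester enolate (the ester α-position is more acidic than the amide α-position) to the less hindered C10 ketone followed by lactonization: attack on the β face, anti to the α-oriented C5 side chain and C19 ester, places the C10 oxygen cis to C19 so that it closes the lactone, and a Zimmerman–Traxler chair with the branched C5 side of the ketone equatorial gives the anti adduct, which is the 9β-H configuration.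

Step 7
Reactants: 11 enone lactone
Product: 12 1β,2β-diol 3-ketone
Conditions: OsO4 (2 mol%), N-methylmorpholine N-oxide, citric acid, t-BuOH–H2O, rt
Reagents that add atoms: N-methylmorpholine N-oxide, C[N+]1([O-])CCOCC1; water, O
Why: Catalytic OsO4 syn-dihydroxylation of the enone alkene from the exo (β) face of the 6-oxabicyclo[3.2.1]octene, away from the diaxial lactone bridge that covers the α face, sets C1 and C2.

Step 8
Reactants: 12 1β,2β-diol 3-ketone
Product: 13 1β,2β-acetonide 3-ketone
Conditions: Me2C(OMe)2, CSA (cat.), acetone, rt
Reagents that add atoms: 2,2-dimethoxypropane, COC(C)(C)OC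
Why: Acetal exchange protects the cis-1,2-diol as the isopropylidene acetal, which also shields the β face of C3.

Step 9
Reactants: 13 1β,2β-acetonide 3-ketone
Product: 14 3β-alcohol acetonide
Conditions: NaBH4, CeCl3·7H2O, MeOH, −40 °C
Reagents that add atoms: none
Why: Borohydride reduction of the C3 ketone (esters, lactone and amide are spared) along the equatorial trajectory on the α side, because the axial β approach is blocked by the syn-axial C1–O bond of the cis-fused dioxolane, should give the axial, all-cis 3β-alcohol, as in reductions of ketones flanked by an isopropylidene acetal.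

Step 10
Reactants: 14 3β-alcohol acetonide
Product: 15 3β-silyl ether acetonide
Conditions: TBSOTf, 2,6-lutidine, CH2Cl2, 0 °C
Reagents that add atoms: tert-butyldimethylsilyl trifluoromethanesulfonate, CC(C)(C)[Si](C)(C)OS(=O)(=O)C(F)(F)F
Why: Silylation of the hindered axial alcohol with the silyl triflate prevents alkoxide formation at C3, and thus retro-aldol opening of ring A, in the next step.

Step 11
Reactants: 15 3β-silyl ether acetonide
Product: 16 ring B β-keto ester (8-ketone, 6β-CO2Me, 9β-H)
Conditions: LiN(SiMe3)2 (1.2 equiv), THF, −78 to −20 °C; AcOH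
Reagents that add atoms: none
Why: Dieckmann condensation in which kinetic deprotonation of the unhindered C6 methylene and 5-exo attack on the C8 ester close ring B; the product rests as its β-keto ester enolate so that C9–H is not removed and the lactone oxygen is not eliminated, and on protonation the C6 ester takes the more stable β position trans to C4.

Step 12
Reactants: 16 ring B β-keto ester
Product: 17 exocyclic methylene ester (C8=C15)
Conditions: Zn, CH2Br2, TiCl4, THF–CH2Cl2, 0 °C to rt
Reagents that add atoms: dibromomethane, BrCBr
Why: Takai–Lombardo methylenation, whose non-basic gem-dimetallic reagent converts the ketone into the exocyclic alkene without deprotonating C6 or C9, while esters, lactone and amide do not react.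

Step 13
Reactants: 17 exocyclic methylene ester
Product: 18 vinyl ketone
Conditions: CH2=CHMgBr (1.3 equiv), THF, −78 to −40 °C; poured into cold 1 M HCl
Reagents that add atoms: vinylmagnesium bromide, C=C[Mg]Br
Why: Acyl substitution at the N-methoxy-N-methylamide through its chelated tetrahedral adduct gives the vinyl ketone without over-addition, the hindered ester and lactone are not attacked at low temperature, and the inverse acid quench keeps the liberated amine from adding to the enone.

Step 14
Reactants: 18 vinyl ketone
Product: 19 protected tetracyclic 17-nor-16-ketone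
Conditions: MeAlCl2 (3 equiv), CH2Cl2, −78 to −30 °C; aq. potassium sodium tartrate
Reagents that add atoms: none
Why: Proposed new method: MeAlCl2 complexes the vinyl ketone and the exocyclic C8=C15 alkene adds through C15 to the carbonyl carbon C16 (Prins/carbonyl-ene type, six-membered chair with the aluminate oxygen equatorial and the vinyl group axial), which gives a temporary six-membered ring (C8–C15–C16–C12–C11–C9) and a tertiary C8 cation; the axial vinyl group then attacks C8 through C14 and the resulting C13 cation is quenched by a pinacol-type 1,2-shift of C12 from C16 to C13, which breaks the temporary ring and regenerates the C16 ketone. The closest known reaction types are the Prins–pinacol ring-enlarging cyclopentane annulation and the alkylaluminium-halide-initiated cyclization of unsaturated ketones through zwitterions that go on to cation–olefin steps and 1,2-shifts; new here is their union, with a tertiary carbocation as the electrophile, to give a bridged bicyclo[3.2.1]octanone. Ring D is closed by the C8–C14 bond in a 5-endo cation–olefin closure, and ring C, last, by the C12–C13 bond made in the suprafacial 1,2-shift. C8 is set because only the α lobe of the cation is reached by the axial vinyl group of a chair whose geometry is fixed by the existing C9 center (9β-H axial, C10 equatorial, as ring B demands), and C13, a bridgehead, can form only in the configuration the bicycle allows. The step needs capture of the C8 cation to outrun proton loss and needs C12 rather than C15 to migrate: the first is secured by an excess of the non-basic Lewis acid and the 1,3-diaxial closeness of vinyl group and cation, the second because the C16–C12 bond is nearly parallel to the empty orbital at C13 whereas C15 lies inside ring D, orthogonal to it, and its shift would give a cyclobutane. The first closure should be reversible, so an adduct with the vinyl group equatorial can return to 18 and drain through the productive chair.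

Step 15
Reactants: 19 protected tetracyclic 17-nor-16-ketone
Product: 20 1β,2β,3β-triol 17-nor-16-ketone methyl ester
Conditions: TFA–H2O (9:1), 0 °C to rt
Reagents that add atoms: none
Why: Acid hydrolysis removes the acetonide and the silyl ether at the ketone stage, before the acid-sensitive exocyclic alkene exists, and touches no stereocenter.

Step 16
Reactants: 20 triol nor-ketone methyl ester
Product: 21 methyl ester of the target gibberellin
Conditions: Zn, CH2Br2, TiCl4 (excess), THF–CH2Cl2, 0 °C to rt
Reagents that add atoms: dibromomethane, BrCBr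
Why: Takai–Lombardo methylenation of the C16 ketone, which being non-basic causes no retro-aldol epimerization at C3 and tolerates the free hydroxyls.

Step 17
Reactants: 21 methyl ester of the target gibberellin
Product: 22 target gibberellin (free C7 acid)
Conditions: LiSPr, HMPA, rt; then 1 M HCl
Reagents that add atoms: none
Why: SN2 demethylation of the hindered methyl ester by thiolate frees the acid while sparing the lactone and avoiding the hydroxide conditions that would epimerize C3 by retro-aldol.

**Compound list**

1 | methyl 2-hydroxy-5-methoxybenzoate | COC(=O)c1cc(OC)ccc1O | starting material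
2 | methyl 3,3-dimethoxy-6-oxocyclohexa-1,4-diene-1-carboxylate | COC(=O)C1=CC(OC)(OC)C=CC1=O | intermediate
3 | 1-(tert-butyldimethylsilyloxy)-1-methoxyethene | C=C(OC)O[Si](C)(C)C(C)(C)C | starting material
4 | methyl (6R)-2-(tert-butyldimethylsilyloxy)-5,5-dimethoxy-6-(2-methoxy-2-oxoethyl)cyclohexa-1,3-diene-1-carboxylate | COC(=O)C1=C(O[Si](C)(C)C(C)(C)C)C=CC(OC)(OC)[C@@H]1CC(=O)OC | intermediate
5 | methyl (1R,6R)-5,5-dimethoxy-6-(2-methoxy-2-oxoethyl)-2-oxocyclohex-3-ene-1-carboxylate (trans keto tautomer, in equilibrium with its enol) | COC(=O)[C@@H]1[C@@H](CC(=O)OC)C(OC)(OC)C=CC1=O | intermediate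
6 | methyl (1S,6R)-5,5-dimethoxy-6-(2-methoxy-2-oxoethyl)-1-methyl-2-oxocyclohex-3-ene-1-carboxylate | COC(=O)[C@@]1(C)[C@@H](CC(=O)OC)C(OC)(OC)C=CC1=O | intermediate
7 | methyl (1S,6R)-6-(2-methoxy-2-oxoethyl)-1-methyl-2,5-dioxocyclohex-3-ene-1-carboxylate | COC(=O)[C@@]1(C)[C@@H](CC(=O)OC)C(=O)C=CC1=O | intermediate
8 | methyl 5-chloro-5-oxopentanoate | COC(=O)CCCC(=O)Cl | starting material
9 | methyl 5-[methoxy(methyl)amino]-5-oxopentanoate | COC(=O)CCCC(=O)N(C)OC | intermediate
10 | hydroxy triester: ring A Δ1-3-ketone with 10α-OH, 4β-Me, 4α-CO2Me, 5β-H, 5-CH2CO2Me; C9 (9β-H series) bears CO2Me and CH2CH2C(O)N(OMe)Me | CON(C)C(=O)CC[C@H](C(=O)OC)[C@]1(O)C=CC(=O)[C@@](C)(C(=O)OC)[C@H]1CC(=O)OC | intermediate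
11 | enone lactone: ring A Δ1-3-ketone, 19,10-lactone (α), 4β-Me, 5β-H, 5-CH2CO2Me; C9 (9β-H series) bears CO2Me and CH2CH2C(O)N(OMe)Me | CON(C)C(=O)CC[C@H](C(=O)OC)[C@@]12OC(=O)[C@@](C)([C@H]1CC(=O)OC)C(=O)C=C2 | intermediate
12 | 1β,2β-dihydroxy 3-ketone of 11 | CON(C)C(=O)CC[C@H](C(=O)OC)[C@@]12OC(=O)[C@@](C)([C@H]1CC(=O)OC)C(=O)[C@@H](O)[C@H]2O | intermediate
13 | 1β,2β-O-isopropylidene 3-ketone | CON(C)C(=O)CC[C@H](C(=O)OC)[C@@]12OC(=O)[C@@](C)([C@H]1CC(=O)OC)C(=O)[C@H]3OC(C)(C)O[C@@H]23 | intermediate
14 | 3β-hydroxy 1β,2β-O-isopropylidene lactone | CON(C)C(=O)CC[C@H](C(=O)OC)[C@@]12OC(=O)[C@@](C)([C@H]1CC(=O)OC)[C@@H](O)[C@H]3OC(C)(C)O[C@@H]23 | intermediate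
15 | 3β-(tert-butyldimethylsilyloxy) 1β,2β-O-isopropylidene lactone | CON(C)C(=O)CC[C@H](C(=O)OC)[C@@]12OC(=O)[C@@](C)([C@H]1CC(=O)OC)[C@@H](O[Si](C)(C)C(C)(C)C)[C@H]3OC(C)(C)O[C@@H]23 | intermediate
16 | ring B β-keto ester: 8-ketone, 6β-CO2Me (6α-H), 5β-H, 9β-H with 9α-CH2CH2C(O)N(OMe)Me; ring A as in 15 | O=C3[C@@H](CCC(=O)N(C)OC)[C@@]12OC(=O)[C@@](C)([C@H]1[C@@H]3C(=O)OC)[C@@H](O[Si](C)(C)C(C)(C)C)[C@H]4OC(C)(C)O[C@@H]24 | intermediate
17 | exocyclic methylene ester: C8=C15H2, otherwise as 16 | C=C3[C@@H](CCC(=O)N(C)OC)[C@@]12OC(=O)[C@@](C)([C@H]1[C@@H]3C(=O)OC)[C@@H](O[Si](C)(C)C(C)(C)C)[C@H]4OC(C)(C)O[C@@H]24 | intermediate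
18 | vinyl ketone: 9α-CH2CH2C(O)CH=CH2, C8=C15H2, otherwise as 17 | C=C3[C@@H](CCC(=O)C=C)[C@@]12OC(=O)[C@@](C)([C@H]1[C@@H]3C(=O)OC)[C@@H](O[Si](C)(C)C(C)(C)C)[C@H]4OC(C)(C)O[C@@H]24 | intermediate
19 | protected 17-nor-16-ketone: gibberellane skeleton, C15 bridge β and C14 bridge α on C8, 9β-H, 6β-CO2Me, 1β,2β-acetonide, 3β-OTBS, 19,10-lactone | O=C1C[C@]23C[C@H]1CC[C@H]2[C@@]12OC(=O)[C@@](C)([C@H]1[C@@H]3C(=O)OC)[C@@H](O[Si](C)(C)C(C)(C)C)[C@H]4OC(C)(C)O[C@@H]24 | intermediate
20 | 1β,2β,3β-trihydroxy 17-nor-16-ketone methyl ester | O=C1C[C@]23C[C@H]1CC[C@H]2[C@@]12OC(=O)[C@@](C)([C@H]1[C@@H]3C(=O)OC)[C@@H](O)[C@@H](O)[C@H]2O | intermediate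
21 | methyl ester of the target gibberellin (C7 methyl ester, C16 exocyclic methylene, 1β,2β,3β-triol, 19,10-lactone) | C=C1C[C@]23C[C@H]1CC[C@H]2[C@@]12OC(=O)[C@@](C)([C@H]1[C@@H]3C(=O)OC)[C@@H](O)[C@@H](O)[C@H]2O | intermediate
22 | target gibberellin: 1β,2β,3β-trihydroxy 19,10-lactone of the gibberellane skeleton with C16 exocyclic methylene and free C7 carboxylic acid | C=C1C[C@]23C[C@H]1CC[C@H]2[C@@]12OC(=O)[C@@](C)([C@H]1[C@@H]3C(=O)O)[C@@H](O)[C@@H](O)[C@H]2O | target

**Step count and risks**

Total step count: 17. Longest linear sequence: 16 steps (steps 1–4 and 6–17; step 5 makes the side arm).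

Steps most likely to fail:

Step 14. The C8 cation may lose a proton before the vinyl group captures it, the first ring closure may occur with the vinyl group equatorial and out of reach of C8, or the Lewis acid may open the acetonide.

Step 6. The addition may show poor simple diastereoselection at C9, the enolate may add in the 1,4 sense or merely enolize the ene-dione, and base may eliminate the new lactone oxygen. The fallback makes the C9–C10 bond by allylboration. It sets out from 7: cross-metathesis of N-methoxy-N-methylpent-4-enamide with allylboronic acid pinacol ester (second-generation Grubbs catalyst) gives the (E)-allylboronate F1. Its thermal or diol-catalysed addition to the C10 ketone of 7 through a closed chair transition state, followed by CSA, gives the homoallylic lactone F2 with the same C9/C10 relationship as 11. Ozonolysis of the terminal vinyl group (ozone, CH2Cl2–MeOH, −78 °C, then Me2S; the electron-poor enone alkene is spared) gives aldehyde F3, NaClO2/NaH2PO4/2-methyl-2-butene gives acid F4, and Me3SiCHN2 in MeOH comes back to the route at 11.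

Step 9. Hydride may be delivered to C3 from the β face and give the 3α-epimer, or methoxide may open the non-enolizable β-keto lactone.

Further compounds
F1 | step 6 | (E)-N-methoxy-N-methyl-6-(4,4,5,5-tetramethyl-1,3,2-dioxaborolan-2-yl)hex-4-enamide | CON(C)C(=O)CC/C=C/CB1OC(C)(C)C(C)(C)O1
F2 | step 6 | homoallylic lactone (analogue of 11 with vinyl in place of CO2Me on C9) | CON(C)C(=O)CC[C@H](C=C)[C@@]12OC(=O)[C@@](C)([C@H]1CC(=O)OC)C(=O)C=C2
F3 | step 6 | aldehyde (analogue of 11 with CHO on C9) | CON(C)C(=O)CC[C@H](C=O)[C@@]12OC(=O)[C@@](C)([C@H]1CC(=O)OC)C(=O)C=C2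
F4 | step 6 | carboxylic acid (analogue of 11 with CO2H on C9) | CON(C)C(=O)CC[C@H](C(=O)O)[C@@]12OC(=O)[C@@](C)([C@H]1CC(=O)OC)C(=O)C=C2
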